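**Strategy.** The route rests on one disconnection: the spiro carbon, which is at once C-2 of the dihydrofuran ring (bonded to both the ring oxygen and the ring CH2) and C-1' of the cyclohexane ring, is removed as a one-carbon unit. In the key step this carbon, as a cyclohexylidene diazoalkane, joins the CH2 and O termini of an ortho-quinone methide released from the atraric acid Mannich base, forming two bonds, the five-membered ring and the spiro stereocentre in one operation. The precursor is a (S)-carvone-derived diazocyclohexane with both hydroxyls silylated and the acid held at the alcohol level; the benzene ring is expanded to the tropone afterwards.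

Key step: step 10

Remark: the SMILES is read as the (2S,2'R,3'S,6'S) isomer; the cyclohexanone behind the diazoalkane carries four substituents on three ring carbons, and its side chain is kept as a silylated primary alcohol (with the tertiary alcohol also silylated) because a methyl ester would not survive hydrazine or hot KOH and free hydroxyls would interfere with the diazoalkane and with dichlorocarbene.

Step 1
Reactants: 1 atraric acid (methyl 2,4-dihydroxy-3,6-dimethylbenzoate); 2 dimethylmethylideneammonium iodide
Product: 3 methyl 5-[(dimethylamino)methyl]-2,4-dihydroxy-3,6-dimethylbenzoate (Mannich base)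
Conditions: K2CO3, MeCN, rt
Reagents that add atoms: none
Why: Mannich reaction (electrophilic aromatic aminomethylation): the preformed iminium ion can only attack C-5, the single unsubstituted ring carbon, which is activated ortho and para by the two hydroxyls.

Step 2
Reactants: 4 (S)-(+)-carvone
Product: 6 (5S)-2,6-dimethyl-5-(prop-1-en-2-yl)cyclohex-2-en-1-one (6-methylcarvone; C-6 epimer mixture), via lithium dienolate 5 (not isolated)
Conditions: LiN(i-Pr)2, THF, −78 °C; MeI, −78 → 0 °C
Reagents that add atoms: iodomethane, CI
Why: Kinetic enolate alkylation: the amide base removes an alpha-prime proton (C-6) of the enone to give cross-conjugated dienolate 5, which is C-methylated; the configuration at C-6 is immaterial because that carbon is enolised again in step 3.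

Step 3
Reactants: 6 6-methylcarvone
Product: 8 (5R,6R)-2,6-dimethyl-6-(prop-2-en-1-yl)-5-(prop-1-en-2-yl)cyclohex-2-en-1-one, via lithium dienolate 7 (not isolated)
Conditions: LiN(i-Pr)2, THF, −78 °C; allyl bromide, −78 °C → rt
Reagents that add atoms: allyl bromide (3-bromoprop-1-ene), C=CCBr
Why: Kinetic enolate alkylation forming a quaternary centre: dienolate 7 should be attacked by the allylic halide on the face opposite the adjacent isopropenyl group, the usual course for 6-substituted carvone enolates, so that allyl ends up trans and methyl cis to that group (6R).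

Step 4
Reactants: 8 6-allyl-6-methylcarvone
Product: 10 (2R,3R,6S)-2,6-dimethyl-2-(prop-2-en-1-yl)-3-(prop-1-en-2-yl)cyclohexan-1-one, via lithium enolate 9 (not isolated)
Conditions: LiBH(s-Bu)3 (L-Selectride), THF, −78 °C; MeOH, NaOMe (cat.), 0 °C → rt
Reagents that add atoms: none
Why: Conjugate (1,4) hydride reduction of a beta-unsubstituted cyclohexenone by a hindered trialkylborohydride, which ignores the two isolated alkenes; protonation of enolate 9 and methoxide equilibration should leave the C-6 methyl equatorial and trans to the axial C-2 methyl (no syn-diaxial methyl pair), so the 6S centre is set under thermodynamic control.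

Step 5
Reactants: 10 saturated ketone
Product: 12 (2R,3R,6S)-2-(3-hydroxypropyl)-2,6-dimethyl-3-(prop-1-en-2-yl)cyclohexan-1-one, via catechol boronate 11 (not isolated)
Conditions: catecholborane, RhCl(PPh3)3 (cat.), THF, 0 °C → rt; NaOH, H2O2, 0 °C
Reagents that add atoms: hydrogen peroxide, OO
Why: Rhodium-catalysed anti-Markovnikov hydroboration and oxidation: under RhCl(PPh3)3 catalysis catecholborane should add to the monosubstituted allyl alkene far faster than to the 1,1-disubstituted isopropenyl group or the hindered ketone, and alkaline peroxide converts boronate 11 into the primary alcohol with no stereocentre affected.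

Step 6
Reactants: 12 primary alcohol
Product: 13 (2R,3S,6S)-3-(2-hydroxypropan-2-yl)-2-(3-hydroxypropyl)-2,6-dimethylcyclohexan-1-one
Conditions: Co(acac)2 (cat.), PhSiH3, O2 (1 atm), THF, rt
Reagents that add atoms: dioxygen, O=O
Why: Mukaiyama hydration (cobalt-catalysed hydrogen-atom transfer, O2 trapping and reduction): the only remaining alkene gives the tertiary radical and hence the Markovnikov tertiary alcohol, while the ketone, the primary alcohol and the existing stereocentres are not involved.

Step 7
Reactants: 13 diol
Product: 14 (2R,3S,6S)-3-[2-(tert-butyldimethylsilyloxy)propan-2-yl]-2-[3-(tert-butyldimethylsilyloxy)propyl]-2,6-dimethylcyclohexan-1-one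
Conditions: TBSOTf, 2,6-lutidine, CH2Cl2, −78 → 0 °C
Reagents that add atoms: tert-butyldimethylsilyl trifluoromethanesulfonate, CC(C)(C)[Si](C)(C)OS(=O)(=O)C(F)(F)F
Why: Silyl ether formation: the silyl triflate with a hindered pyridine base silylates the primary and the tertiary hydroxyl alike, so that no O–H group is left to protonate the diazoalkane, to add to the quinone methide or to react with dichlorocarbene later.

Step 8
Reactants: 14 bis-silyl ketone
Product: 15 hydrazone of 14
Conditions: N2H4·H2O (excess), Et3N, EtOH, reflux
Reagents that add atoms: hydrazine, NN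
Why: Hydrazone condensation: excess hydrazine under forcing conditions should convert this 2,2,6-trisubstituted ketone as it does 2,2,6-trimethylcyclohexanone, the silyl ethers are inert to hydrazine (an ester side chain would give the hydrazide), and the epimerisable C-6 methyl stays in its stable equatorial position.

Step 9
Reactants: 15 hydrazone
Product: 16 (2R,3S,6S)-3-[2-(tert-butyldimethylsilyloxy)propan-2-yl]-2-[3-(tert-butyldimethylsilyloxy)propyl]-1-diazo-2,6-dimethylcyclohexane (cold THF solution used at once)
Conditions: (COCl)2, DMSO, THF, −78 °C; 15, Et3N, −78 °C; cold filtration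
Reagents that add atoms: none
Why: Dehydrogenation of a hydrazone with activated dimethyl sulfoxide (Swern-type oxidation): the NH2 nitrogen is sulfenylated by chlorodimethylsulfonium chloride and triethylamine then eliminates dimethyl sulfide, which should deliver the non-stabilised diazoalkane at a temperature at which it neither loses N2 nor forms the azine.

Step 10
Reactants: 3 Mannich base; 16 diazoalkane
Product: 20 methyl (2S,2'R,3'S,6'S)-3'-[2-(tert-butyldimethylsilyloxy)propan-2-yl]-2'-[3-(tert-butyldimethylsilyloxy)propyl]-6-hydroxy-2',4,6',7-tetramethyl-3H-spiro[1-benzofuran-2,1'-cyclohexane]-5-carboxylate, via ammonium iodide 17 (not isolated), via phenoxide betaine 18 (not isolated), via quinone methide 19 (not isolated)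
Conditions: 3 (excess), MeI (1.0 equiv to 3), MeCN, rt, then evaporation; Cs2CO3, THF, −78 °C; solution of 16; −78 °C → rt
Reagents that add atoms: none
Why: Proposed new method: Cs2CO3 turns ammonium salt 17 into betaine 18, which expels trimethylamine, and the quinone methide 19 so released is attacked at its unhindered exocyclic CH2 by the nucleophilic diazo carbon of 16, which re-aromatises the ring as a phenoxide and leaves a tertiary alkyldiazonium ion (first bond, CH2–C-2). Nitrogen is lost at once and the tertiary cation, or its tight ion pair, is captured by the adjacent phenoxide oxygen in a 5-exo-tet O–C closure that forms the dihydrofuran ring (second bond, O–C-2). The closest known reaction type is the formal [4+1] annulation of ortho-quinone methides with sulfur ylides or acceptor-stabilised diazo esters; its extension to a hindered, non-stabilised diazoalkane has not been shown. Configuration at the new spiro carbon is decided when the C–O bond forms: approach of oxygen along the axial direction, anti to the axial methyl on the neighbouring quaternary carbon, is the less hindered path and places the ArCH2 branch equatorial, which is also the more stable arrangement (2S). The step needs C-alkylation of the diazo carbon in preference to its protonation, and O-capture of the cation in preference to 1,2-shift or elimination; the aprotic carbonate medium, the silylated hydroxyls and the ester-chelated, poorly acidic remaining phenol serve the first need, and the phenoxide held in a five-membered array next to the cation serves the second.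

Step 11
Reactants: 20 spiro-dihydrobenzofuran phenol
Product: 21 methyl (2S,2'R,3'S,6'S)-3'-[2-(tert-butyldimethylsilyloxy)propan-2-yl]-2'-[3-(tert-butyldimethylsilyloxy)propyl]-3a-(dichloromethyl)-2',4,6',7-tetramethyl-6-oxo-3a,6-dihydro-3H-spiro[1-benzofuran-2,1'-cyclohexane]-5-carboxylate (C-3a epimer mixture)
Conditions: CHCl3, 50% aq KOH, BnEt3NCl (cat.), 40 °C
Reagents that add atoms: chloroform, ClC(Cl)Cl
Why: Abnormal Reimer–Tiemann reaction (dearomative C-alkylation of a phenoxide by dichlorocarbene): with both ortho carbons and the para carbon substituted, attack at the ring-fusion para carbon C-3a cannot re-aromatise and should give the 4-dichloromethylcyclohexa-2,5-dienone, as known for ring-fused para-alkylphenols such as 5,6,7,8-tetrahydro-2-naphthol; C-3a forms as an epimer mixture, which is harmless because this carbon becomes sp2 again in step 12.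

Step 12
Reactants: 21 dichloromethyl dienone
Product: 22 methyl (2S,2'R,3'S,6'S)-3'-[2-(tert-butyldimethylsilyloxy)propan-2-yl]-2'-[3-(tert-butyldimethylsilyloxy)propyl]-2',5,6',8-tetramethyl-7-oxo-3,7-dihydrospiro[cyclohepta[b]furan-2,1'-cyclohexane]-6-carboxylate
Conditions: Bu3SnH (slow addition), AIBN (cat.), K2CO3, benzene, 80 °C
Reagents that add atoms: none
Why: Radical one-carbon ring expansion of Dowd–Beckwith type, the known route from 4-dichloromethylcyclohexa-2,5-dienones to tropones: chlorine abstraction gives a chloromethyl radical that should close 3-exo onto C-4 (the methyl-bearing beta-carbon of the keto-ester alkene, giving a doubly stabilised radical) and not onto the oxygen-bearing ring-fusion carbon, the cyclopropylcarbinyl radical opens to the seven-membered ring, and loss of the second chlorine as HCl leaves the tropone with CH inserted between C-3a and the methyl-bearing carbon.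

Step 13
Reactants: 22 bis-silyl tropone
Product: 23 methyl (2S,2'R,3'S,6'S)-3'-(2-hydroxypropan-2-yl)-2'-(3-hydroxypropyl)-2',5,6',8-tetramethyl-7-oxo-3,7-dihydrospiro[cyclohepta[b]furan-2,1'-cyclohexane]-6-carboxylate
Conditions: HF·pyridine, pyridine, THF, 0 °C → rt
Reagents that add atoms: none
Why: Fluoride-mediated silyl ether cleavage: buffered HF·pyridine removes both silyl groups under weakly acidic, non-nucleophilic conditions that should spare the tropone, the methyl ester and the tertiary alkyl aryl ether.

Step 14
Reactants: 23 tropone diol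
Product: 25 3-[(2S,2'R,3'S,6'S)-3'-(2-hydroxypropan-2-yl)-6-(methoxycarbonyl)-2',5,6',8-tetramethyl-7-oxo-3,7-dihydrospiro[cyclohepta[b]furan-2,1'-cyclohexan]-2'-yl]propanoic acid (target), via aldehyde 24 (not isolated)
Conditions: TEMPO (cat.), PhI(OAc)2, MeCN–pH 7 buffer, rt
Reagents that add atoms: water, O
Why: Oxoammonium (TEMPO) oxidation of a primary alcohol through aldehyde 24 and its hydrate to the carboxylic acid: the tertiary alcohol cannot be oxidised and the near-neutral aqueous medium avoids the base to which tropones are sensitive.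

**Compound list**

1 | atraric acid (methyl 2,4-dihydroxy-3,6-dimethylbenzoate) | COC(=O)c1c(C)cc(O)c(C)c1O | starting material
2 | dimethylmethylideneammonium iodide | C=[N+](C)C.[I-] | starting material
3 | methyl 5-[(dimethylamino)methyl]-2,4-dihydroxy-3,6-dimethylbenzoate (Mannich base) | COC(=O)c1c(C)c(CN(C)C)c(O)c(C)c1O | intermediate
4 | (S)-(+)-carvone, (5S)-2-methyl-5-(prop-1-en-2-yl)cyclohex-2-en-1-one | CC1=CC[C@H](C(C)=C)CC1=O | starting material
5 | lithium dienolate of 4, deprotonated at C-6 (formed in situ) | CC1=CC[C@H](C(C)=C)C=C1[O-].[Li+] | intermediate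
6 | (5S)-2,6-dimethyl-5-(prop-1-en-2-yl)cyclohex-2-en-1-one (6-methylcarvone, C-6 epimer mixture) | CC1=CC[C@H](C(C)=C)C(C)C1=O | intermediate
7 | lithium dienolate of 6 (formed in situ) | CC1=CC[C@H](C(C)=C)C(C)=C1[O-].[Li+] | intermediate
8 | (5R,6R)-2,6-dimethyl-6-(prop-2-en-1-yl)-5-(prop-1-en-2-yl)cyclohex-2-en-1-one (allyl trans to isopropenyl) | O=C1C(C)=CC[C@H](C(C)=C)[C@@]1(C)CC=C | intermediate
9 | lithium enolate of 10 (formed in situ) | [Li+].[O-]C1=C(C)CC[C@H](C(C)=C)[C@@]1(C)CC=C | intermediate
10 | (2R,3R,6S)-2,6-dimethyl-2-(prop-2-en-1-yl)-3-(prop-1-en-2-yl)cyclohexan-1-one | O=C1[C@@H](C)CC[C@H](C(C)=C)[C@@]1(C)CC=C | intermediate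
11 | (2R,3R,6S)-2-[3-(1,3,2-benzodioxaborol-2-yl)propyl]-2,6-dimethyl-3-(prop-1-en-2-yl)cyclohexan-1-one (formed in situ) | O=C1[C@@H](C)CC[C@H](C(C)=C)[C@@]1(C)CCCB1Oc2ccccc2O1 | intermediate
12 | (2R,3R,6S)-2-(3-hydroxypropyl)-2,6-dimethyl-3-(prop-1-en-2-yl)cyclohexan-1-one | O=C1[C@@H](C)CC[C@H](C(C)=C)[C@@]1(C)CCCO | intermediate
13 | (2R,3S,6S)-3-(2-hydroxypropan-2-yl)-2-(3-hydroxypropyl)-2,6-dimethylcyclohexan-1-one | O=C1[C@@H](C)CC[C@H](C(C)(C)O)[C@@]1(C)CCCO | intermediate
14 | (2R,3S,6S)-3-[2-(tert-butyldimethylsilyloxy)propan-2-yl]-2-[3-(tert-butyldimethylsilyloxy)propyl]-2,6-dimethylcyclohexan-1-one | O=C1[C@@H](C)CC[C@H](C(C)(C)O[Si](C)(C)C(C)(C)C)[C@@]1(C)CCCO[Si](C)(C)C(C)(C)C | intermediate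
15 | hydrazone of 14 (C=N geometry not defined) | NN=C1[C@@H](C)CC[C@H](C(C)(C)O[Si](C)(C)C(C)(C)C)[C@@]1(C)CCCO[Si](C)(C)C(C)(C)C | intermediate
16 | (2R,3S,6S)-3-[2-(tert-butyldimethylsilyloxy)propan-2-yl]-2-[3-(tert-butyldimethylsilyloxy)propyl]-1-diazo-2,6-dimethylcyclohexane | [N-]=[N+]=C1[C@@H](C)CC[C@H](C(C)(C)O[Si](C)(C)C(C)(C)C)[C@@]1(C)CCCO[Si](C)(C)C(C)(C)C | intermediate
17 | [2,4-dihydroxy-5-(methoxycarbonyl)-3,6-dimethylphenyl]methyl(trimethyl)ammonium iodide (formed in situ) | COC(=O)c1c(C)c(C[N+](C)(C)C)c(O)c(C)c1O.[I-] | intermediate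
18 | phenoxide betaine of 17, deprotonated at the hydroxyl ortho to the CH2N group (formed in situ) | COC(=O)c1c(C)c(C[N+](C)(C)C)c([O-])c(C)c1O | intermediate
19 | ortho-quinone methide, methyl 6-hydroxy-2,5-dimethyl-3-methylidene-4-oxocyclohexa-1,5-diene-1-carboxylate (formed in situ) | COC(=O)C1=C(C)C(=C)C(=O)C(C)=C1O | intermediate
20 | methyl (2S,2'R,3'S,6'S)-3'-[2-(tert-butyldimethylsilyloxy)propan-2-yl]-2'-[3-(tert-butyldimethylsilyloxy)propyl]-6-hydroxy-2',4,6',7-tetramethyl-3H-spiro[1-benzofuran-2,1'-cyclohexane]-5-carboxylate | COC(=O)c1c(C)c2c(c(C)c1O)O[C@@]1(C2)[C@@H](C)CC[C@H](C(C)(C)O[Si](C)(C)C(C)(C)C)[C@@]1(C)CCCO[Si](C)(C)C(C)(C)C | intermediate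
21 | 3a-(dichloromethyl)-6-oxo-3a,6-dihydro analogue of 20 (C-3a epimer mixture) | COC(=O)C1=C(C)C2(C(Cl)Cl)C[C@]3(OC2=C(C)C1=O)[C@@H](C)CC[C@H](C(C)(C)O[Si](C)(C)C(C)(C)C)[C@@]3(C)CCCO[Si](C)(C)C(C)(C)C | intermediate
22 | methyl (2S,2'R,3'S,6'S)-3'-[2-(tert-butyldimethylsilyloxy)propan-2-yl]-2'-[3-(tert-butyldimethylsilyloxy)propyl]-2',5,6',8-tetramethyl-7-oxo-3,7-dihydrospiro[cyclohepta[b]furan-2,1'-cyclohexane]-6-carboxylate | COC(=O)c1c(C)cc2c(c(C)c1=O)O[C@@]1(C2)[C@@H](C)CC[C@H](C(C)(C)O[Si](C)(C)C(C)(C)C)[C@@]1(C)CCCO[Si](C)(C)C(C)(C)C | intermediate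
23 | methyl (2S,2'R,3'S,6'S)-3'-(2-hydroxypropan-2-yl)-2'-(3-hydroxypropyl)-2',5,6',8-tetramethyl-7-oxo-3,7-dihydrospiro[cyclohepta[b]furan-2,1'-cyclohexane]-6-carboxylate | COC(=O)c1c(C)cc2c(c(C)c1=O)O[C@@]1(C2)[C@@H](C)CC[C@H](C(C)(C)O)[C@@]1(C)CCCO | intermediate
24 | aldehyde of 23, 2'-(3-oxopropyl) side chain (formed in situ) | COC(=O)c1c(C)cc2c(c(C)c1=O)O[C@@]1(C2)[C@@H](C)CC[C@H](C(C)(C)O)[C@@]1(C)CCC=O | intermediate
25 | 3-[(2S,2'R,3'S,6'S)-3'-(2-hydroxypropan-2-yl)-6-(methoxycarbonyl)-2',5,6',8-tetramethyl-7-oxo-3,7-dihydrospiro[cyclohepta[b]furan-2,1'-cyclohexan]-2'-yl]propanoic acid | COC(=O)c1c(C)cc2c(c(C)c1=O)O[C@@]1(C2)[C@@H](C)CC[C@H](C(C)(C)O)[C@@]1(C)CCC(=O)O | target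

**Step count and risks**

Total step count: 14. Longest linear sequence: 13 steps (steps 2 to 14, from (S)-carvone 4 to 25); step 1 is the only step of the second branch.

Steps most likely to fail:

1. Step 10 (Proposed new method). What may go wrong: the diazoalkane may be protonated, or may lose N2 and undergo a 1,2-hydrogen shift, before it meets the quinone methide; the quinone methide may oligomerise; the tertiary cation may eliminate or rearrange instead of closing the ring. The fallback uses known chemistry, sets out from hydrazone 15 and returns at 20. Iodine and tetramethylguanidine (Barton vinyl iodide synthesis) would convert 15 into the alkenyl iodide F1. Iodine–lithium exchange with t-BuLi would give the alkenyllithium F2. Used in excess as base and nucleophile, F2 would add to quinone methide 19 released from ammonium iodide 17 (conjugate addition of an organometallic to an ortho-quinone methide; the doubly ortho-substituted ester is shielded), giving the ortho-(cyclohexenylmethyl)phenol F3. Acid-mediated phenol–alkene cycloisomerisation (BF3·OEt2, CH2Cl2, −40 °C), the classical closure of spiro-dihydrobenzofurans, would then protonate the methyl-bearing alkene carbon and trap the resulting tertiary cation with the phenol oxygen under the same axial preference, giving 20.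

2. Step 11. What may go wrong: dichlorocarbene may attack the methyl-bearing ortho carbon or the phenoxide oxygen in place of the ring-fusion para carbon, and the dienone may degrade in warm hydroxide by opening of its vinylogous ester. The fallback sets out from 20 and returns at 21. It is a photochemical Reimer–Tiemann reaction, in which the bond is made by radical-pair coupling and not by a carbene. Irradiation of 20 in CHCl3 with Et3N at room temperature, without hydroxide, should cause electron transfer from the excited phenoxide to chloroform. Collapse of the phenoxyl/dichloromethyl radical pair at the para carbon, the site of highest spin density, would give 21 directly; no new compound is involved.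

3. Step 9. What may go wrong: azine formation or over-oxidation during the dehydrogenation, and loss of N2 from the diazoalkane during filtration and transfer. The fallback sets out from ketone 14 and returns at 16. Condensation of 14 with 2-(trifluoromethyl)benzenesulfonohydrazide (acid catalysis, aprotic solvent) would give the N-sulfonylhydrazone F4. Its sodium salt F5 (NaH, THF) should fragment below room temperature (Bamford–Stevens reaction) to the arenesulfinate and diazoalkane 16. The diazoalkane would be generated in the flask that already holds betaine 18, so that no oxidant and no ammonium salt is present.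

**Further compounds**

F1 | step 10 | (5S,6R)-5-[2-(tert-butyldimethylsilyloxy)propan-2-yl]-6-[3-(tert-butyldimethylsilyloxy)propyl]-1-iodo-2,6-dimethylcyclohex-1-ene | IC1=C(C)CC[C@H](C(C)(C)O[Si](C)(C)C(C)(C)C)[C@@]1(C)CCCO[Si](C)(C)C(C)(C)C
F2 | step 10 | alkenyllithium from F1 (lithium in place of iodine) | [Li]C1=C(C)CC[C@H](C(C)(C)O[Si](C)(C)C(C)(C)C)[C@@]1(C)CCCO[Si](C)(C)C(C)(C)C
F3 | step 10 | methyl 5-{[(5S,6R)-5-[2-(tert-butyldimethylsilyloxy)propan-2-yl]-6-[3-(tert-butyldimethylsilyloxy)propyl]-2,6-dimethylcyclohex-1-en-1-yl]methyl}-2,4-dihydroxy-3,6-dimethylbenzoate | COC(=O)c1c(C)c(CC2=C(C)CC[C@H](C(C)(C)O[Si](C)(C)C(C)(C)C)[C@@]2(C)CCCO[Si](C)(C)C(C)(C)C)c(O)c(C)c1O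
F0 | step 11 | none | none
F4 | step 9 | N'-[(2R,3S,6S)-3-[2-(tert-butyldimethylsilyloxy)propan-2-yl]-2-[3-(tert-butyldimethylsilyloxy)propyl]-2,6-dimethylcyclohexylidene]-2-(trifluoromethyl)benzenesulfonohydrazide | O=S(=O)(NN=C1[C@@H](C)CC[C@H](C(C)(C)O[Si](C)(C)C(C)(C)C)[C@@]1(C)CCCO[Si](C)(C)C(C)(C)C)c1ccccc1C(F)(F)F
F5 | step 9 | sodium salt of F4 (deprotonated at the sulfonamide nitrogen) | [Na+].O=S(=O)([N-]N=C1[C@@H](C)CC[C@H](C(C)(C)O[Si](C)(C)C(C)(C)C)[C@@]1(C)CCCO[Si](C)(C)C(C)(C)C)c1ccccc1C(F)(F)F
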